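**Retrosynthetic overview**

1. Target ⇒ 2',5'-dihydroxy-5,6,7,8-tetramethoxyflavone by cleaving only the 5-OMe (peri to the C4 carbonyl) ⇒ its 2',5'-dibenzyl ether by O-debenzylation.
2. Ring C ⇒ the O1–C2 bond and the C2=C3 unsaturation come from an iodine/DMSO oxidative cyclisation of a 2'-hydroxychalcone.
3. Key C–C bond (C2–C3 of the flavone) ⇒ Claisen–Schmidt aldol condensation of 2-hydroxy-3,4,5,6-tetramethoxyacetophenone with 2,5-bis(benzyloxy)benzaldehyde.
4. Ketone ⇒ 3,4,5-trimethoxyphenol (ortho C-acetylation, bromination of the last ring C–H, CuBr/NaOMe methoxylation); aldehyde ⇒ 2,5-dihydroxybenzaldehyde + benzyl bromide.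
5. Ring order: ring A and ring B are present in the starting benzenes; ring C is the only ring built, closed in the step after the aldol.

Assumption: the target has no stereocentre and no stereogenic double bond, so it is achiral, there is no enantiomer to select, and the route needs no stereocontrol.

**Route**

Step 1
Reactants: 1 3,4,5-trimethoxyphenol
Product: 3 1-(2-hydroxy-4,5,6-trimethoxyphenyl)ethanone, via difluoroboron chelate 2 (not isolated)
Conditions: AcOH, BF3·OEt2 (3 equiv), 90 °C, 2 h; then H2O, 60 °C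
Reagents that add atoms: acetic acid, CC(=O)O
Why: BF3-promoted Friedel–Crafts C-acetylation occurs at one of the two equivalent positions ortho to the phenol of the symmetric arene, the product being held as the six-membered BF2 chelate 2 (which blocks a second acylation) until water hydrolyses it.

Step 2
Reactants: 3 1-(2-hydroxy-4,5,6-trimethoxyphenyl)ethanone
Product: 4 1-(3-bromo-2-hydroxy-4,5,6-trimethoxyphenyl)ethanone
Conditions: NBS (1.05 equiv), MeCN, 0 °C to rt, 1 h
Reagents that add atoms: N-bromosuccinimide, O=C1CCC(=O)N1Br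
Why: Electrophilic aromatic bromination takes the single remaining ring C–H, which is ortho to the phenol and para to a methoxy group and therefore reacts far faster than the acetyl α-position.

Step 3
Reactants: 4 1-(3-bromo-2-hydroxy-4,5,6-trimethoxyphenyl)ethanone
Product: 5 1-(2-hydroxy-3,4,5,6-tetramethoxyphenyl)ethanone
Conditions: NaOMe (25% in MeOH, 6 equiv), CuBr (0.2 equiv), DMF, 110 °C, 5 h, N2; acidic work-up
Reagents that add atoms: sodium methoxide, C[O-].[Na+]
Why: Copper-catalysed Ullmann-type methoxylation (the reaction type that turns 5-bromovanillin into syringaldehyde) replaces the aryl bromide next to a phenoxide by OMe, while the doubly ortho-substituted ketone is too hindered to self-condense.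

Step 4
Reactants: 6 2,5-dihydroxybenzaldehyde
Product: 7 2,5-bis(benzyloxy)benzaldehyde
Conditions: BnBr (2.3 equiv), K2CO3 (3 equiv), DMF, 60 °C, 4 h
Reagents that add atoms: benzyl bromide, BrCc1ccccc1
Why: Williamson ether synthesis on both phenoxides gives benzyl ethers that survive aqueous KOH and hot iodine/DMSO and are later removed under neutral conditions.

Step 5
Reactants: 5 1-(2-hydroxy-3,4,5,6-tetramethoxyphenyl)ethanone; 7 2,5-bis(benzyloxy)benzaldehyde (1.2 equiv)
Product: 9 (E)-3-[2,5-bis(benzyloxy)phenyl]-1-(2-hydroxy-3,4,5,6-tetramethoxyphenyl)prop-2-en-1-one, via aldol adduct 8 (not isolated)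
Conditions: KOH (50% aq, 10 equiv), EtOH, rt, 36 h; acidic work-up
Reagents that add atoms: none
Why: In this Claisen–Schmidt crossed aldol condensation the ketone enolate adds to the non-enolisable aldehyde and the racemic aldol 8 dehydrates by E1cB to the conjugated chalcone, formed as the thermodynamically favoured E alkene, so no stereocentre is kept.

Step 6
Reactants: 9 (E)-3-[2,5-bis(benzyloxy)phenyl]-1-(2-hydroxy-3,4,5,6-tetramethoxyphenyl)prop-2-en-1-one
Product: 11 2-[2,5-bis(benzyloxy)phenyl]-5,6,7,8-tetramethoxy-4H-chromen-4-one, via flavanone 10 (not isolated)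
Conditions: I2 (0.1 equiv), DMSO, 130 °C, 2 h
Reagents that add atoms: none
Why: Iodine-catalysed oxidative cyclisation proceeds by 6-endo oxa-Michael closure to racemic flavanone 10 and iodination/HI elimination across C2–C3, with DMSO reoxidising HI to I2, which removes the C2 stereocentre and closes ring C.

Step 7
Reactants: 11 2-[2,5-bis(benzyloxy)phenyl]-5,6,7,8-tetramethoxy-4H-chromen-4-one
Product: 12 2-(2,5-dihydroxyphenyl)-5,6,7,8-tetramethoxy-4H-chromen-4-one
Conditions: H2 (1 atm), 10% Pd/C, THF/MeOH 1:1, rt, 3 h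
Reagents that add atoms: none
Why: Catalytic hydrogenolysis cleaves the two benzylic C–O bonds, while the chromone C2=C3 bond (a vinylogous ester) and the aryl methyl ethers are inert at 1 atm and room temperature.

Step 8
Reactants: 12 2-(2,5-dihydroxyphenyl)-5,6,7,8-tetramethoxy-4H-chromen-4-one
Product: 14 2-(2,5-dihydroxyphenyl)-5-hydroxy-6,7,8-trimethoxy-4H-chromen-4-one (5,2',5'-trihydroxy-6,7,8-trimethoxyflavone), via tris(dichloroboryl) ether 13 (not isolated)
Conditions: BCl3 (1 M in CH2Cl2, 5 equiv), CH2Cl2, 0 °C to rt, 3 h, N2; then H2O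
Reagents that add atoms: none
Why: In this chelation-directed Lewis acid ether cleavage, boron held between the C4 carbonyl and the peri 5-OMe delivers chloride to that methyl group only, the 6-, 7- and 8-OMe groups cannot chelate and survive, and water then hydrolyses the B–O bonds of 13.

**Compound list**

1 | 3,4,5-trimethoxyphenol | COc1cc(O)cc(OC)c1OC | starting material
2 | difluoroboron chelate of 3 (2,2-difluoro-5,6,7-trimethoxy-4-methyl-1,3,2-benzodioxaborinine, zwitterionic form; not isolated) | CC1=[O+][B-](F)(F)Oc2cc(OC)c(OC)c(OC)c12 | intermediate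
3 | 1-(2-hydroxy-4,5,6-trimethoxyphenyl)ethanone | CC(=O)c1c(O)cc(OC)c(OC)c1OC | intermediate
4 | 1-(3-bromo-2-hydroxy-4,5,6-trimethoxyphenyl)ethanone | CC(=O)c1c(O)c(Br)c(OC)c(OC)c1OC | intermediate
5 | 1-(2-hydroxy-3,4,5,6-tetramethoxyphenyl)ethanone | CC(=O)c1c(O)c(OC)c(OC)c(OC)c1OC | intermediate
6 | 2,5-dihydroxybenzaldehyde | O=Cc1cc(O)ccc1O | starting material
7 | 2,5-bis(benzyloxy)benzaldehyde | O=Cc1cc(OCc2ccccc2)ccc1OCc1ccccc1 | intermediate
8 | 3-[2,5-bis(benzyloxy)phenyl]-3-hydroxy-1-(2-hydroxy-3,4,5,6-tetramethoxyphenyl)propan-1-one (racemic aldol adduct; not isolated) | O=C(CC(O)c1cc(OCc2ccccc2)ccc1OCc1ccccc1)c1c(O)c(OC)c(OC)c(OC)c1OC | intermediate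
9 | (E)-3-[2,5-bis(benzyloxy)phenyl]-1-(2-hydroxy-3,4,5,6-tetramethoxyphenyl)prop-2-en-1-one | O=C(/C=C/c1cc(OCc2ccccc2)ccc1OCc1ccccc1)c1c(O)c(OC)c(OC)c(OC)c1OC | intermediate
10 | 2-[2,5-bis(benzyloxy)phenyl]-5,6,7,8-tetramethoxychroman-4-one (racemic flavanone; not isolated) | COc1c(OC)c(OC)c2C(=O)CC(c3cc(OCc4ccccc4)ccc3OCc3ccccc3)Oc2c1OC | intermediate
11 | 2-[2,5-bis(benzyloxy)phenyl]-5,6,7,8-tetramethoxy-4H-chromen-4-one | COc1c(OC)c(OC)c2c(=O)cc(-c3cc(OCc4ccccc4)ccc3OCc3ccccc3)oc2c1OC | intermediate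
12 | 2-(2,5-dihydroxyphenyl)-5,6,7,8-tetramethoxy-4H-chromen-4-one | COc1c(OC)c(OC)c2c(=O)cc(-c3cc(O)ccc3O)oc2c1OC | intermediate
13 | 5-(dichloroboryloxy)-2-[2,5-bis(dichloroboryloxy)phenyl]-6,7,8-trimethoxy-4H-chromen-4-one (5-O–B chelated to the C4 carbonyl; not isolated) | COc1c(OC)c(OB(Cl)Cl)c2c(=O)cc(-c3cc(OB(Cl)Cl)ccc3OB(Cl)Cl)oc2c1OC | intermediate
14 | 2-(2,5-dihydroxyphenyl)-5-hydroxy-6,7,8-trimethoxy-4H-chromen-4-one (5,2',5'-trihydroxy-6,7,8-trimethoxyflavone; achiral) | COc1c(OC)c(O)c2c(=O)cc(-c3cc(O)ccc3O)oc2c1OC | target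

**Totals**

Total step count: 8.
Longest linear sequence: 7 steps (steps 1, 2, 3, 5, 6, 7 and 8 from compound 1); step 4 is a one-step side branch from compound 6.

**Three steps most likely to fail, each with a fallback**

Step 3 (CuBr/NaOMe methoxylation of the hindered ortho-bromophenol 4). The risks are hydrodebromination back to 3 and stalling at partial conversion. The fallback introduces the oxygen by formylation and Dakin oxidation instead of a copper coupling; it sets out from 3 and comes back at 5. Duff formylation of 3 (hexamethylenetetramine, CF3CO2H, 80 °C, then aqueous HCl) at the only free ring position gives 3-acetyl-2-hydroxy-4,5,6-trimethoxybenzaldehyde F1. Dakin oxidation (H2O2, aqueous NaOH, 0 °C), in which the ortho-hydroxy aldehyde reacts much faster than the hindered ketone, gives 1-(2,3-dihydroxy-4,5,6-trimethoxyphenyl)ethanone F2. Forming the dianion (NaH, 2.1 equiv, DMSO) and adding MeI (1.0 equiv) methylates the more nucleophilic, non-chelated 3-oxide and returns 5.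

Step 6 (iodine/DMSO oxidative cyclisation of 9). The risks are HI-mediated loss of a benzyl group or of the 5-methyl group at 130 °C, and stalling at flavanone 10. The fallback builds ring C without any oxidation, through a 1,3-diketone made by an intermolecular Claisen condensation; it sets out from 7 (used together with ketone 5) and comes back at 11. Pinnick oxidation of 7 (NaClO2, NaH2PO4, 2-methyl-2-butene, t-BuOH/H2O) gives 2,5-bis(benzyloxy)benzoic acid F3, and (COCl)2 with catalytic DMF in CH2Cl2 gives 2,5-bis(benzyloxy)benzoyl chloride F4. The dianion of 5 (LiN(SiMe3)2, 3.5 equiv, THF, −78 °C) is C-acylated by F4 (−78 °C to rt; any O-acylated ester converges by Baker–Venkataraman acyl shift under the excess base) to give 1-[2,5-bis(benzyloxy)phenyl]-3-(2-hydroxy-3,4,5,6-tetramethoxyphenyl)propane-1,3-dione F5. Cyclodehydration (catalytic TsOH·H2O, toluene, 80 °C) then gives 11.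

Step 8 (BCl3 cleavage of the 5-OMe in 12). The risks are incomplete reaction or further loss of the neighbouring 6-OMe, on a hydroquinone that oxidises easily in air. The fallback carries the 5-oxygen as a benzyl ether so that the last step is a neutral hydrogenolysis; it sets out from 5 and comes back at 14.
- BCl3 (2.5 equiv, CH2Cl2, 0 °C to rt) cleaves the 6-OMe of 5 ortho to the acetyl group by chelation, giving the symmetric 1-(2,6-dihydroxy-3,4,5-trimethoxyphenyl)ethanone F6.
- Mono-benzylation (BnBr 1.0 equiv, K2CO3, acetone, reflux; the remaining OH is deactivated by hydrogen bonding to the carbonyl) gives 1-[2-(benzyloxy)-6-hydroxy-3,4,5-trimethoxyphenyl]ethanone F7.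
- Claisen–Schmidt condensation with 7 (KOH, EtOH, rt) gives (E)-1-[2-(benzyloxy)-6-hydroxy-3,4,5-trimethoxyphenyl]-3-[2,5-bis(benzyloxy)phenyl]prop-2-en-1-one F8.
- I2 (0.1 equiv) in DMSO at 130 °C gives 5-(benzyloxy)-2-[2,5-bis(benzyloxy)phenyl]-6,7,8-trimethoxy-4H-chromen-4-one F9.
- H2 (1 atm), 10% Pd/C, THF/MeOH removes all three benzyl groups and gives 14.

**Further compounds**

F1 | step 3 | 3-acetyl-2-hydroxy-4,5,6-trimethoxybenzaldehyde | CC(=O)c1c(O)c(C=O)c(OC)c(OC)c1OC
F2 | step 3 | 1-(2,3-dihydroxy-4,5,6-trimethoxyphenyl)ethanone | CC(=O)c1c(O)c(O)c(OC)c(OC)c1OC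
F3 | step 6 | 2,5-bis(benzyloxy)benzoic acid | O=C(O)c1cc(OCc2ccccc2)ccc1OCc1ccccc1
F4 | step 6 | 2,5-bis(benzyloxy)benzoyl chloride | O=C(Cl)c1cc(OCc2ccccc2)ccc1OCc1ccccc1
F5 | step 6 | 1-[2,5-bis(benzyloxy)phenyl]-3-(2-hydroxy-3,4,5,6-tetramethoxyphenyl)propane-1,3-dione | O=C(CC(=O)c1c(O)c(OC)c(OC)c(OC)c1OC)c1cc(OCc2ccccc2)ccc1OCc1ccccc1
F6 | step 8 | 1-(2,6-dihydroxy-3,4,5-trimethoxyphenyl)ethanone | CC(=O)c1c(O)c(OC)c(OC)c(OC)c1O
F7 | step 8 | 1-[2-(benzyloxy)-6-hydroxy-3,4,5-trimethoxyphenyl]ethanone | CC(=O)c1c(O)c(OC)c(OC)c(OC)c1OCc1ccccc1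
F8 | step 8 | (E)-1-[2-(benzyloxy)-6-hydroxy-3,4,5-trimethoxyphenyl]-3-[2,5-bis(benzyloxy)phenyl]prop-2-en-1-one | O=C(/C=C/c1cc(OCc2ccccc2)ccc1OCc1ccccc1)c1c(O)c(OC)c(OC)c(OC)c1OCc1ccccc1
F9 | step 8 | 5-(benzyloxy)-2-[2,5-bis(benzyloxy)phenyl]-6,7,8-trimethoxy-4H-chromen-4-one | COc1c(OC)c(OCc2ccccc2)c2c(=O)cc(-c3cc(OCc4ccccc4)ccc3OCc3ccccc3)oc2c1OC
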